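**Retrosynthetic overview**

1. The methylene bridge is made last: C5 of dihydrobenzofuran diol 17 adds to the methylidene pyrandione 23, generated in the flask from pyranone 21 and CH2=NMe2+ I−.
2. The dihydrofuran ring comes from a [4+1] annulation. The C2–C3 bond joins the electrophilic CH2 of ortho-quinone methide 14 to the chiral allylic sulfonium ylide 13, which acts as a nucleophilic stand-in for the carbinol carbon C2 (normally an electrophile, as in methacrolein). The phenoxide then displaces the sulfide with inversion and fixes (2S).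
3. The quinone methide comes from Mannich base 6. Two MOM ethers leave only the ketone-chelated phenol free, so the ring can close on one oxygen only.
4. Aryl ketone 4 comes from phloroglucinol and (S)-2-methylbutanoic acid (chiral pool); pyranone 21 from pentan-3-one and malonyl dichloride.
5. Ring order: benzene ring bought; pyranone ring and dihydrofuran ring built separately; the two halves joined last.

Assumption: the target is read as (2S) at the dihydrofuran carbon and (S) in the 2-methylbutanoyl group; the minor C2 epimer from step 7 is removed by chromatography.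

**Route**

Step 1
Reactants: 1 phloroglucinol; 2 (S)-2-methylbutanoic acid
Product: 4 (2S)-2-methyl-1-(2,4,6-trihydroxyphenyl)butan-1-one, via (S)-2-methylbutanoyl chloride 3 (not isolated)
Conditions: 2, (COCl)2, DMF (cat.), CH2Cl2, 0 °C → rt, then evaporate; 1, AlCl3 (4 equiv), PhNO2–CH2Cl2, 0 °C → rt
Reagents that add atoms: none
Why: Friedel–Crafts acylation of the very electron-rich ring stops at the mono-ketone because the product is deactivated as its aluminium chelate; the (S) centre comes from the chiral-pool acid and is kept by staying at or below room temperature.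

Step 2
Reactants: 4 (2S)-2-methyl-1-(2,4,6-trihydroxyphenyl)butan-1-one
Product: 5 (2S)-1-[2-hydroxy-4,6-bis(methoxymethoxy)phenyl]-2-methylbutan-1-one
Conditions: MOMCl (2.2 equiv), iPr2NEt (2.5 equiv), CH2Cl2, 0 °C → rt
Reagents that add atoms: chloromethyl methyl ether (MOMCl), COCCl
Why: O-alkylation (MOM ether formation) takes the para OH and one ortho OH, while the last ortho OH stays free because it is locked in a hydrogen bond to the ketone, the usual selectivity for 2,4,6-trihydroxyaryl ketones.

Step 3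
Reactants: 5 (2S)-1-[2-hydroxy-4,6-bis(methoxymethoxy)phenyl]-2-methylbutan-1-one
Product: 6 (2S)-1-{3-[(dimethylamino)methyl]-2-hydroxy-4,6-bis(methoxymethoxy)phenyl}-2-methylbutan-1-one
Conditions: CH2=NMe2+ I− (1.1 equiv), Et3N (1.2 equiv), CH2Cl2, 0 °C → rt
Reagents that add atoms: N,N-dimethylmethyleneiminium iodide (Eschenmoser's salt), C=[N+](C)C.[I-]
Why: Mannich reaction with a preformed iminium salt goes ortho to the free phenol (C3), since the other open carbon sits between two MOM ethers and is both more hindered and not assisted by the phenoxide.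

Step 4
Reactants: 7 (2R,5R)-hexane-2,5-diol
Product: 8 (2R,5R)-hexane-2,5-diyl dimethanesulfonate
Conditions: MsCl (2.3 equiv), Et3N (3 equiv), CH2Cl2, 0 °C
Reagents that add atoms: methanesulfonyl chloride, CS(=O)(=O)Cl
Why: Sulfonylation of both secondary alcohols on oxygen leaves the two stereocentres untouched.

Step 5
Reactants: 8 (2R,5R)-hexane-2,5-diyl dimethanesulfonate
Product: 9 (2S,5S)-2,5-dimethylthiolane
Conditions: Na2S·9H2O (1.2 equiv), DMSO, rt
Reagents that add atoms: sodium sulfide (Na2S, used as the nonahydrate), [Na+].[Na+].[S-2]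
Why: Two successive SN2 displacements by sulfide (the second a 5-exo ring closure) invert both centres, turning (2R,5R) into the C2-symmetric (2S,5S) sulfide.

Step 6
Reactants: 9 (2S,5S)-2,5-dimethylthiolane; 10 3-bromo-2-methylprop-1-ene (methallyl bromide)
Product: 11 (2S,5S)-2,5-dimethyl-1-(2-methylprop-2-en-1-yl)thiolan-1-ium tetrafluoroborate
Conditions: 10 (3 equiv), AgBF4 (1.0 equiv), acetone, 0 °C → rt, dark
Reagents that add atoms: silver tetrafluoroborate (AgBF4), [Ag+].F[B-](F)(F)F
Why: S-alkylation is driven to completion by precipitation of AgBr, and because the sulfide is C2-symmetric its two lone pairs are equivalent, so a single sulfonium salt forms.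

Step 7
Reactants: 6 (2S)-1-{3-[(dimethylamino)methyl]-2-hydroxy-4,6-bis(methoxymethoxy)phenyl}-2-methylbutan-1-one; 11 (2S,5S)-2,5-dimethyl-1-(2-methylprop-2-en-1-yl)thiolan-1-ium tetrafluoroborate
Product: 16 (2S)-1-[(2S)-4,6-bis(methoxymethoxy)-2-(prop-1-en-2-yl)-2,3-dihydro-1-benzofuran-7-yl]-2-methylbutan-1-one, via ammonium iodide 12 (not isolated), via sulfonium ylide 13 (not isolated), via ortho-quinone methide 14 (not isolated), via sulfonium phenoxide betaine 15 (not isolated)
Conditions: MeI (1.1 equiv), MeCN, rt, then evaporate; 11 (1.3 equiv), LiN(SiMe3)2 (2.3 equiv), THF, −78 → 0 °C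
Reagents that add atoms: none
Why: Proposed new method: base converts 12 into quinone methide 14 by loss of NMe3 and 11 into the allylic ylide 13, whose carbanion carbon (the future C2, an alcohol-level carbon used as a nucleophile instead of in its normal electrophilic role) adds to the exocyclic CH2 of 14 on the ylide face left open by the thiolane (the ring methyl syn to the S–C bond blocks the other face, the isopropenyl group points away from the ring) to give the (R)-sulfonium betaine 15, and the only free ring oxygen then displaces the sulfide in a 5-exo SN2 step with inversion to set (2S); the closest known chemistry is the [4+1] annulation of ortho-quinone methides with sulfur ylides and the asymmetric epoxidation with 2-methylallyl ylides of 2,5-dimethylthiolane, where the (2R,5R) sulfide gives (S,S) epoxides, the sense of induction that with the (2S,5S) sulfide leads to (2S) here, and base is kept to the stoichiometric amount so that the ketone α-centre is not enolised.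

Step 8
Reactants: 16 (2S)-1-[(2S)-4,6-bis(methoxymethoxy)-2-(prop-1-en-2-yl)-2,3-dihydro-1-benzofuran-7-yl]-2-methylbutan-1-one
Product: 17 (2S)-1-[(2S)-4,6-dihydroxy-2-(prop-1-en-2-yl)-2,3-dihydro-1-benzofuran-7-yl]-2-methylbutan-1-one
Conditions: HCl (1 M) in MeOH, rt, stop at full conversion
Reagents that add atoms: none
Why: Acid-catalysed acetal methanolysis (MOM removal) is fast for these ketone-conjugated aryl acetals, so dilute acid at room temperature suffices and the 1,1-disubstituted alkene, the allylic aryl ether and both stereocentres are left alone.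

Step 9
Reactants: 18 pentan-3-one
Product: 19 (Z)-3-(trimethylsilyloxy)pent-2-ene
Conditions: Me3SiOTf (1.1 equiv), Et3N (1.3 equiv), CH2Cl2, 0 °C
Reagents that add atoms: trimethylsilyl trifluoromethanesulfonate, C[Si](C)(C)OS(=O)(=O)C(F)(F)F
Why: Soft enolisation and O-silylation of a symmetrical ketone gives one regioisomeric silyl enol ether (mainly Z; the geometry is lost in the next step).

Step 10
Reactants: 19 (Z)-3-(trimethylsilyloxy)pent-2-ene; 20 malonyl dichloride
Product: 21 6-ethyl-4-hydroxy-5-methyl-2H-pyran-2-one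
Conditions: Et2O, −78 °C → rt
Reagents that add atoms: none
Why: C-acylation of the silyl enol ether by one acid chloride, then O-acylation (lactonisation) of the resulting enol by the second, builds the 4-hydroxy-2-pyranone in one operation (Effenberger-type pyranone synthesis).

Step 11
Reactants: 17 (2S)-1-[(2S)-4,6-dihydroxy-2-(prop-1-en-2-yl)-2,3-dihydro-1-benzofuran-7-yl]-2-methylbutan-1-one; 21 6-ethyl-4-hydroxy-5-methyl-2H-pyran-2-one
Product: 24 6-ethyl-4-hydroxy-3-({(2S)-4,6-dihydroxy-7-[(2S)-2-methylbutanoyl]-2-(prop-1-en-2-yl)-2,3-dihydro-1-benzofuran-5-yl}methyl)-5-methyl-2H-pyran-2-one (CNP0261501.1), via pyranone Mannich base 22 (not isolated), via methylidene dione 23 (not isolated)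
Conditions: 21 (1.2 equiv), CH2=NMe2+ I− (1.2 equiv), CHCl3, rt, 1 h; then 17 (1.0 equiv), 40 °C
Reagents that add atoms: N,N-dimethylmethyleneiminium iodide (Eschenmoser's salt), C=[N+](C)C.[I-]
Why: Mannich reaction of the pyranone followed by loss of dimethylamine gives the strongly electrophilic methylidene dione, which is trapped in a Michael (Friedel–Crafts-type) addition by C5, the only free ring carbon of 17, and no stereocentre is touched.

**Compound list**

1 | phloroglucinol (benzene-1,3,5-triol) | Oc1cc(O)cc(O)c1 | starting material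
2 | (S)-2-methylbutanoic acid | CC[C@H](C)C(=O)O | starting material
3 | (S)-2-methylbutanoyl chloride (formed in the flask) | CC[C@H](C)C(=O)Cl | intermediate
4 | (2S)-2-methyl-1-(2,4,6-trihydroxyphenyl)butan-1-one | CC[C@H](C)C(=O)c1c(O)cc(O)cc1O | intermediate
5 | (2S)-1-[2-hydroxy-4,6-bis(methoxymethoxy)phenyl]-2-methylbutan-1-one | CC[C@H](C)C(=O)c1c(O)cc(OCOC)cc1OCOC | intermediate
6 | (2S)-1-{3-[(dimethylamino)methyl]-2-hydroxy-4,6-bis(methoxymethoxy)phenyl}-2-methylbutan-1-one | CC[C@H](C)C(=O)c1c(O)c(CN(C)C)c(OCOC)cc1OCOC | intermediate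
7 | (2R,5R)-hexane-2,5-diol | C[C@@H](O)CC[C@@H](C)O | starting material
8 | (2R,5R)-hexane-2,5-diyl dimethanesulfonate | C[C@@H](OS(C)(=O)=O)CC[C@@H](C)OS(C)(=O)=O | intermediate
9 | (2S,5S)-2,5-dimethylthiolane | C[C@H]1CC[C@H](C)S1 | intermediate
10 | 3-bromo-2-methylprop-1-ene (methallyl bromide) | C=C(C)CBr | starting material
11 | (2S,5S)-2,5-dimethyl-1-(2-methylprop-2-en-1-yl)thiolan-1-ium tetrafluoroborate | C[C@H]1CC[C@H](C)[S+]1CC(C)=C.F[B-](F)(F)F | intermediate
12 | {2-hydroxy-4,6-bis(methoxymethoxy)-3-[(2S)-2-methylbutanoyl]phenyl}-N,N,N-trimethylmethanaminium iodide (formed in the flask) | CC[C@H](C)C(=O)c1c(O)c(C[N+](C)(C)C)c(OCOC)cc1OCOC.[I-] | intermediate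
13 | (2S,5S)-2,5-dimethylthiolan-1-ium 2-methylprop-2-en-1-ylide (formed in the flask) | C[C@H]1CC[C@H](C)[S+]1[CH-]C(C)=C | intermediate
14 | 3,5-bis(methoxymethoxy)-2-[(2S)-2-methylbutanoyl]-6-methylidenecyclohexa-2,4-dien-1-one (formed in the flask) | C=C1C(=O)C(C(=O)[C@@H](C)CC)=C(OCOC)C=C1OCOC | intermediate
15 | (2S,5S)-1-{(2R)-1-[2-oxido-4,6-bis(methoxymethoxy)-3-((2S)-2-methylbutanoyl)phenyl]-3-methylbut-3-en-2-yl}-2,5-dimethylthiolan-1-ium, zwitterion (formed in the flask) | C=C(C)[C@@H](Cc1c([O-])c(C(=O)[C@@H](C)CC)c(OCOC)cc1OCOC)[S+]1[C@@H](C)CC[C@@H]1C | intermediate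
16 | (2S)-1-[(2S)-4,6-bis(methoxymethoxy)-2-(prop-1-en-2-yl)-2,3-dihydro-1-benzofuran-7-yl]-2-methylbutan-1-one | C=C(C)[C@@H]1Cc2c(OCOC)cc(OCOC)c(C(=O)[C@@H](C)CC)c2O1 | intermediate
17 | (2S)-1-[(2S)-4,6-dihydroxy-2-(prop-1-en-2-yl)-2,3-dihydro-1-benzofuran-7-yl]-2-methylbutan-1-one | C=C(C)[C@@H]1Cc2c(O)cc(O)c(C(=O)[C@@H](C)CC)c2O1 | intermediate
18 | pentan-3-one | CCC(=O)CC | starting material
19 | (Z)-3-(trimethylsilyloxy)pent-2-ene | C/C=C(/CC)O[Si](C)(C)C | intermediate
20 | malonyl dichloride (propanedioyl dichloride) | O=C(Cl)CC(=O)Cl | starting material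
21 | 6-ethyl-4-hydroxy-5-methyl-2H-pyran-2-one | CCc1oc(=O)cc(O)c1C | intermediate
22 | 3-[(dimethylamino)methyl]-6-ethyl-4-hydroxy-5-methyl-2H-pyran-2-one (formed in the flask) | CCc1oc(=O)c(CN(C)C)c(O)c1C | intermediate
23 | 6-ethyl-5-methyl-3-methylidene-2H-pyran-2,4(3H)-dione (formed in the flask) | CCC1=C(C)C(=O)C(=C)C(=O)O1 | intermediate
24 | 6-ethyl-4-hydroxy-3-({(2S)-4,6-dihydroxy-7-[(2S)-2-methylbutanoyl]-2-(prop-1-en-2-yl)-2,3-dihydro-1-benzofuran-5-yl}methyl)-5-methyl-2H-pyran-2-one (CNP0261501.1) | C=C(C)[C@@H]1Cc2c(O)c(Cc3c(O)c(C)c(CC)oc3=O)c(O)c(C(=O)[C@@H](C)CC)c2O1 | target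

**Step count and risks**

Total step count: 11 (steps 4–6 make the chiral sulfonium salt, steps 9–10 the pyranone).
Longest linear sequence: 6 (steps 1, 2, 3, 7, 8, 11).

The three steps most likely to fail:

Step 7 ([4+1] annulation). The risks are proton shuffling between ylide and phenol, attack through the far end of the allyl ylide, and modest face control. The fallback sets out from 12 and comes back at 16. It keeps the C2–C3 disconnection but uses a soft nitronate as the polarity-reversed C2 nucleophile and moves stereocontrol to a catalytic step. NaNO2 in DMF converts 10 into 2-methyl-3-nitroprop-1-ene F1. With iPr2NEt in MeCN at rt, 12 releases 14, which is trapped by the nitronate of F1 to give (2S)-1-[2-hydroxy-4,6-bis(methoxymethoxy)-3-(3-methyl-2-nitrobut-3-en-1-yl)phenyl]-2-methylbutan-1-one F2 as both epimers at the nitro carbon. Zerovalent palladium (Pd2(dba)3·CHCl3, 2.5 mol %) with a DACH-phenyl Trost ligand and Cs2CO3 in CH2Cl2 ionises the allylic nitro group. The two epimers converge on one π-allyl complex and the phenoxide closes the five-membered ring enantioselectively to 16. I have not fixed which ligand enantiomer gives (2S); both are commercial and a pilot run decides.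

Step 3 (aminomethylation). The risks are attack at C5 between the two MOM ethers instead of C3, and over-reaction. The fallback sets out from 5 and comes back at 14. Magnesium-phenoxide-directed ortho-formylation (MgCl2, Et3N, paraformaldehyde, MeCN, reflux) can only deliver formaldehyde next to the free OH and gives 2-hydroxy-4,6-bis(methoxymethoxy)-3-[(2S)-2-methylbutanoyl]benzaldehyde F3. NaBH4 in MeOH at −20 °C reduces the aldehyde, not the chelated hindered ketone, to (2S)-1-[2-hydroxy-3-(hydroxymethyl)-4,6-bis(methoxymethoxy)phenyl]-2-methylbutan-1-one F4. Ac2O (1.05 equiv) and pyridine at 0 °C acetylate only the primary alcohol to give {2-hydroxy-4,6-bis(methoxymethoxy)-3-[(2S)-2-methylbutanoyl]phenyl}methyl acetate F5. Under the step 7 conditions, without MeI, deprotonated F5 loses acetate and delivers 14.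

Step 8 (MOM removal). The risk is acid damage to the isopropenyl group and the allylic aryl ether. The fallback sets out from 4 and comes back at 17. It replaces the acetals by silyl ethers that leave with fluoride. TBSCl (2.1 equiv) and imidazole in DMF give (2S)-1-[2-hydroxy-4,6-bis(tert-butyldimethylsilyloxy)phenyl]-2-methylbutan-1-one F6. The step 3 conditions give (2S)-1-{3-[(dimethylamino)methyl]-2-hydroxy-4,6-bis(tert-butyldimethylsilyloxy)phenyl}-2-methylbutan-1-one F7. The step 7 conditions take it through the methiodide F8, the quinone methide F9 and the betaine F10 to (2S)-1-[(2S)-4,6-bis(tert-butyldimethylsilyloxy)-2-(prop-1-en-2-yl)-2,3-dihydro-1-benzofuran-7-yl]-2-methylbutan-1-one F11. Bu4NF buffered with AcOH in THF at 0 °C then gives 17 without acid.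

Further compounds

F1 | step 7 | 2-methyl-3-nitroprop-1-ene | C=C(C)C[N+](=O)[O-]
F2 | step 7 | (2S)-1-[2-hydroxy-4,6-bis(methoxymethoxy)-3-(3-methyl-2-nitrobut-3-en-1-yl)phenyl]-2-methylbutan-1-one (both epimers at the nitro carbon) | CC[C@H](C)C(=O)c1c(O)c(CC(C(C)=C)[N+](=O)[O-])c(OCOC)cc1OCOC
F3 | step 3 | 2-hydroxy-4,6-bis(methoxymethoxy)-3-[(2S)-2-methylbutanoyl]benzaldehyde | CC[C@H](C)C(=O)c1c(O)c(C=O)c(OCOC)cc1OCOC
F4 | step 3 | (2S)-1-[2-hydroxy-3-(hydroxymethyl)-4,6-bis(methoxymethoxy)phenyl]-2-methylbutan-1-one | CC[C@H](C)C(=O)c1c(O)c(CO)c(OCOC)cc1OCOC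
F5 | step 3 | {2-hydroxy-4,6-bis(methoxymethoxy)-3-[(2S)-2-methylbutanoyl]phenyl}methyl acetate | CC[C@H](C)C(=O)c1c(O)c(COC(C)=O)c(OCOC)cc1OCOC
F6 | step 8 | (2S)-1-[2-hydroxy-4,6-bis(tert-butyldimethylsilyloxy)phenyl]-2-methylbutan-1-one | CC[C@H](C)C(=O)c1c(O)cc(O[Si](C)(C)C(C)(C)C)cc1O[Si](C)(C)C(C)(C)C
F7 | step 8 | (2S)-1-{3-[(dimethylamino)methyl]-2-hydroxy-4,6-bis(tert-butyldimethylsilyloxy)phenyl}-2-methylbutan-1-one | CC[C@H](C)C(=O)c1c(O)c(CN(C)C)c(O[Si](C)(C)C(C)(C)C)cc1O[Si](C)(C)C(C)(C)C
F8 | step 8 | {2-hydroxy-4,6-bis(tert-butyldimethylsilyloxy)-3-[(2S)-2-methylbutanoyl]phenyl}-N,N,N-trimethylmethanaminium iodide | CC[C@H](C)C(=O)c1c(O)c(C[N+](C)(C)C)c(O[Si](C)(C)C(C)(C)C)cc1O[Si](C)(C)C(C)(C)C.[I-]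
F9 | step 8 | 3,5-bis(tert-butyldimethylsilyloxy)-2-[(2S)-2-methylbutanoyl]-6-methylidenecyclohexa-2,4-dien-1-one | C=C1C(=O)C(C(=O)[C@@H](C)CC)=C(O[Si](C)(C)C(C)(C)C)C=C1O[Si](C)(C)C(C)(C)C
F10 | step 8 | (2S,5S)-1-{(2R)-1-[2-oxido-4,6-bis(tert-butyldimethylsilyloxy)-3-((2S)-2-methylbutanoyl)phenyl]-3-methylbut-3-en-2-yl}-2,5-dimethylthiolan-1-ium, zwitterion | C=C(C)[C@@H](Cc1c([O-])c(C(=O)[C@@H](C)CC)c(O[Si](C)(C)C(C)(C)C)cc1O[Si](C)(C)C(C)(C)C)[S+]1[C@@H](C)CC[C@@H]1C
F11 | step 8 | (2S)-1-[(2S)-4,6-bis(tert-butyldimethylsilyloxy)-2-(prop-1-en-2-yl)-2,3-dihydro-1-benzofuran-7-yl]-2-methylbutan-1-one | C=C(C)[C@@H]1Cc2c(O[Si](C)(C)C(C)(C)C)cc(O[Si](C)(C)C(C)(C)C)c(C(=O)[C@@H](C)CC)c2O1
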